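20% of target in 10.0 min at 37 °C, against 10% in 15.0 min at 29 °C: from these two early readings I reckon the pace of both new flasks.

| setting | south-east | south-west | noon | winter |
|---|---|---|---|---|
| starting material | 0.25 M | 0.38 M | 0.50 M | 0.50 M |
| partner | 2.5 equiv | 2.5 equiv | 2.50 equiv | 2.50 equiv |
| temperature | 29 °C | 37 °C | 40 °C | 25 °C |
| remark | run made earlier | run made earlier |  |  |
| time |  |  | 40 min | 40 min |

- south-east (time / min: target / %): 15.0: 10; 25.0: 16; 40.0: 23; 50.0: 22; 60.0: 29; 80.0: 32
- south-west (time / min: target / %): 3.00: 6; 10.0: 20; 15.0: 25; 25.0: 35; 40.0: 41; 50.0: 42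

(readings scatter by 1.5 percentage points)

* the flask that comes out highest in amount of target, in percent of the starting material charged, or "all alike" when all lie within 1.5 percentage points (noon / winter / all alike)
* target at the end, in percent of the starting material charged, noon
* target at the end, in percent of the starting material charged, winter

- the numbers in the tables scatter with a standard deviation of 1.5 percentage points
- a reading or a percentage of target counts all its forms, free or not

First I take one step, starting material + partner → target, first order in each. Early yield per minute over c_partner gives, as readings with their scatter: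

k(south-east) = 0.0107 M⁻¹ min⁻¹; k(south-west) = 0.0211 M⁻¹ min⁻¹; Ea = 66.2 kJ mol⁻¹

k(noon) = 0.0269 M⁻¹ min⁻¹; k(winter) = 0.00749 M⁻¹ min⁻¹

θ(noon) = 1.35; θ(winter) = 0.374

This clock θ, the product k·c_partner·t at the flask's temperature, is the pseudo-first-order exponent. With partner held constant, 1 − exp(−θ) gives 74.0% for noon and 31.2% for winter.

Second, I let partner be consumed from its 2.50 equiv. The integrated second-order law lowers these to 67.4% and 29.6%.

Third, whatever else the flask does, I read from the runs on the same clock. South-west reaches θ = 1.00 with 42%, where the second step gives 57.8%, and its last two readings differ by 1 percentage point. Noon's clock runs further than that, so I commit to a yield above 42%. Winter's θ lies above south-west at 15.0 min (0.300, 25%) and below south-east at 60.0 min (0.400, 29%), so I read winter between those two yields.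

The forecast gives noon, with 45% for noon and 29% for winter, the latter at the top of my bracket: “Winter is still kinetically limited”.

The simulation gives 46.3% for noon and 25.6% for winter, so noon comes out highest.

    starting material + partner → side product (k = 0.0110 M⁻¹ min⁻¹, Ea = 69.0 kJ mol⁻¹)
    starting material + partner ⇌ intermediate A (K = 2.50 M⁻¹, k = 0.0180 M⁻¹ min⁻¹, Ea = 73.0 kJ mol⁻¹, ΔH = −30.0 kJ mol⁻¹)
    partner + intermediate A ⇌ intermediate B (K = 1.80 M⁻¹, k = 0.0140 M⁻¹ min⁻¹, Ea = 63.0 kJ mol⁻¹, ΔH = −14.0 kJ mol⁻¹)
    intermediate A ⇌ intermediate C (K = 33.0, k = 0.0260 min⁻¹, Ea = 84.0 kJ mol⁻¹, ΔH = −20.0 kJ mol⁻¹)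
    intermediate A → target (k = 0.120 min⁻¹, Ea = 96.0 kJ mol⁻¹)
    partner ⇌ dormant form (K = 0.970, k = 0.0100 min⁻¹, Ea = 92.0 kJ mol⁻¹, ΔH = −22.0 kJ mol⁻¹)
    starting material + target ⇌ idle adduct, settled at all times (K = 2.50 M⁻¹, ΔH = 16.0 kJ mol⁻¹)
    (constants at 25 °C)

In noon, 92.1% of the starting material is converted, while side product stands at 32.4% at 40.0 min. The neighbour flask, noon with 4.20 equiv of partner, has an estimated θ = 2.26, and its target reaches 51.3%, which is 5 points above noon.

The data are calculated with constants of no real substance.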